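The easy mistake in this flask is to count nucleophile by its charge.

electrophile 26 mM; nucleophile 46.8 mM; buffer base 26.0 mM; buffer acid 26.0 mM; protic impurity 1.30 mM; time 30 min

    electrophile + nucleophile → acid + target + leaving group (k1 = 0.125 M⁻¹ s⁻¹)
    nucleophile + protic impurity → quenched reagent (k2 = 0.684 M⁻¹ s⁻¹)
    electrophile + target ⇌ idle adduct, settled at all times (K3 = 16.3 M⁻¹)
    target → over-reaction product (k4 = 4.97 × 10⁻⁷ s⁻¹)
    protonated nucleophile ⇌ nucleophile + acid, settled at all times (K5 = 7.9 × 10⁻⁹ M)
    buffer acid ⇌ buffer base + acid, settled at all times (K6 = 1.6 × 10⁻⁹ M)

- part of the electrophile that has reacted at 30 min
- pH of the solution at 30 min

- acid is the free proton; pH is minus the decimal logarithm of its molar concentration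
- percent here means electrophile units held: one idle adduct counts as two
- what is said of target includes idle adduct
- in an amount of target, one idle adduct counts as one target
- what has gone from electrophile into another species counts as reacted, even if it can come back
- run time (flask): 30 min

The flask seems to contradict itself. It holds 46.8 mM of nucleophile against 26 mM of electrophile, and the half-life of electrophile by step 1 at the charged concentrations is 2.0 min, so 30 min ought to leave 0.00267 %. But that sum holds nucleophile at its charge, and each coupling spends nucleophile and frees acid.

Each electrophile that couples removes two free bases: the nucleophile it consumes and the base that takes up its acid. So I carry the spare base, meaning buffer base plus nucleophile, minus impurity, minus two for each electrophile charged: 19.5 mM. Free base, nucleophile plus buffer base, is then the spare base plus two for each electrophile not yet coupled, with the impurity counted in full.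

I work with what is left. Let u be electrophile not yet coupled, free or idle. Taking the spare base as evenly split between the two bases, the proton balances give nucleophile 53.3 % of free base, and with target near its full amount the idle adduct leaves 70.2 % of u free. The ratio of u to free base then falls exponentially from 0.364, with a half-life of 12.7 min, longer than the 2.0 min above, and it is the spare base, not the charge of nucleophile, that stands in that half-life. After 30 min the ratio is 0.0705, so I expect 95.7 % of this flask's electrophile reacted.

The forecast gives 96 % (94 % to 97.5 %) and pH 8.21 (8.15 to 8.3), with the pH falling “as the buffer takes up most of the acid”.

The simulation of this flask gives 96.3 % reacted and pH 8.20, inside both ranges. That range for the reacted part would be wrong for a neighbour charged with 6.5 mM of buffer base, all else the same. The neighbour's spare base is 19.5 mM less 19.5 mM, which is nothing, so its free base is two for each uncoupled electrophile, and one over u grows steadily: a second-order tail. With nucleophile about 74.8 % of free base, I reckon 90.2 % reacted. The neighbour reaches 90.5 %, with 11 % of its nucleophile left.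

All constants were drawn at random within sensible limits; the flask was simulated.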